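The free catalyst was what I watched in the blue flask, the one asked about, with the hotter teal run beside it.

in all of them: starting material 0.010 M; free catalyst 0.5 mol%; second catalyst 0.05 mol%

| flask | partner | capture agent | temperature | remark | time |
|---|---|---|---|---|---|
| blue | 1 equiv | 1 mM | 110 °C | the very flask that is asked about, followed so far |  |
| teal | 1 equiv | 1 mM | 116 °C | run made earlier |  |
| flask | 1.00 equiv | 1.00 mM | 110 °C |  | 3.0 h |

| run | time / min | product / % |
|---|---|---|
| blue | 12.0 | 10.1 |
| blue | 20.0 | 18.2 |
| blue | 30.0 | 25.5 |
| blue | 50.0 | 33.3 |
| blue | 80.0 | 36.9 |
| blue | 150 | 37.9 |
| teal | 12.0 | 13.2 |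
| teal | 20.0 | 20.6 |
| teal | 30.0 | 26.3 |
| teal | 50.0 | 29.1 |
| teal | 80.0 | 29.7 |
| teal | 150 | 30.8 |

(readings scatter by 0.3 percentage points)

- what is taken out of product is counted as made
- what was read earlier has a scatter of 0.3 percentage points, one standard deviation
- on the list of suspects stand: starting material + free catalyst -> free catalyst + open intermediate; second catalyst + open intermediate <-> catalyst intermediate; partner + catalyst intermediate -> second catalyst + product; free catalyst -> spent catalyst; open intermediate + capture agent -> trapped intermediate
- "the catalyst" is free catalyst with its forms; second catalyst is a second catalyst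
- additions bring no volume worth counting

- south: at 3.0 h add partner, 50.0% of the amount charged, then wait 1.5 h
- east: at 3.0 h add free catalyst, 100% of the amount charged, then wait 1.5 h
- north: at 3.0 h raise the temperature by 15 K, then wait 1.5 h
- north-west: at 3.0 h take out 90% of the product then present, then wait 1.5 h
- west: change nothing and wait 1.5 h more

* product, in percent of the starting material first charged, at 3.0 h
* the remedy with the largest gain of product, or "none" below 2 percentage points (south / east / north / north-west / west / none)
* product present, with what was taken out counted in, in percent of the starting material first charged, after south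
* product present, with what was taken out counted in, in percent of the starting material first charged, after north-west

**Catalyst life.** Between 30.0 min and 50.0 min the blue gap to the last reading shrank at 0.0496 min⁻¹, which I read as a life of 20.2 min. Teal stopped lower than blue, at 30.8% against 37.9%, while subtraction left 62.1% of the blue partner, so I blamed a dying catalyst and not a lack of partner. The time 3.0 h is 8.93 lives, which leaves about 0.0133% of the free catalyst by my reckoning, so I put blue at its last reading.

**First way.** I called the catalyst's reach the natural logarithm of the charged fraction of starting material over the fraction left once the catalyst has died, 0.476 in the blue flask; it is a pseudo-first-order constant multiplied by the catalyst's life. That figure came from counting one starting material per product, by which blue kept 62.1%.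

**Second way.** Rate times life should give the same number, but running the late blue line back to zero time gave 54.9% consumed, a reach of 0.796. The line cheated: blue made 10.1% in its first 12.0 min and 8.1 percentage points in the next 8.00 min, faster later, so the opening minutes do not follow it. I kept the count, as a floor, since it ignores anything the capture agent took.

**My reckoning.** I assumed that a fresh charge at the same temperature has the same reach, so east, at 100% of the charge, should turn the same share of the 62.1% into product, a gain of 24 points.

**The forecast.** It gave 38% (37.5% to 38.6%), east as best, 38% after south and 38% after north-west, on this ground: “Fresh catalyst converts about 48 % of the remaining 52 %”. Its 52 differs from my 62.1%.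

**The result.** The flask gave 37.9%, with east bringing 23 points, and 37.9% after south and 37.9% after north-west. Starting material left at 180 min was 60.5%, not the forecast's 52, yet the ranking stood.

    starting material + free catalyst → free catalyst + open intermediate (k = 7.62 L mol⁻¹ s⁻¹, Ea = 57.0 kJ mol⁻¹)
    second catalyst + open intermediate ⇌ catalyst intermediate (K = 32000 L mol⁻¹, k = 469 L mol⁻¹ s⁻¹, Ea = 59.0 kJ mol⁻¹, ΔH = −51.0 kJ mol⁻¹)
    partner + catalyst intermediate → second catalyst + product (k = 501 L mol⁻¹ s⁻¹, Ea = 53.0 kJ mol⁻¹)
    free catalyst → spent catalyst (k = 7.59 × 10⁻⁴ s⁻¹, Ea = 115 kJ mol⁻¹)
    open intermediate + capture agent → trapped intermediate (k = 0.0974 L mol⁻¹ s⁻¹, Ea = 58.0 kJ mol⁻¹)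
    (constants at 110 °C)

**Second flask.** The neighbour charged with 2 mol% of free catalyst carries 4.00 times the loading, so the reach predicts 14.9% of its starting material left, and it ended at 13.4%.

The runs are simulated with made-up constants, noise included.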